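Assumption: ethyl (1S,2R)-2-aminocyclopentane-1-carboxylate hydrochloride (the ethyl ester of ent-cispentacin) and 12-bromododec-1-ene are taken as catalogue compounds.

**Retrosynthetic overview**
- The intramolecular nitrone–alkene cycloaddition is set aside; both pyridines come off last through one double hydroboration / B-alkyl Suzuki coupling of bis-alkene 10 with two molecules of 3-bromopyridine.
- C3 is traced back to the carbonyl of a cis-fused bicyclic isoxazolidin-5-one 6: Grignard addition gives the C3–C bond, then convex-face ionic hydrogenation of the N,O-hemiketal sets C3.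
- The isoxazolidinone ring is closed by N-oxygenation of a secondary amine (N–O bond) followed by acyl-transfer lactonisation (O–C3 bond).
- C3a and C6a are bought as (1S,2R)-cis-2-aminocyclopentanecarboxylate; the N-chain is attached by alkylation.
- Ring order: cyclopentane (purchased), then the isoxazolidine (as its lactone), then the two pyridines (purchased as 3-bromopyridine).

**Route**

Step 1
Reactants: 1 ethyl (1S,2R)-2-aminocyclopentane-1-carboxylate hydrochloride; 2 12-bromododec-1-ene
Product: 3 ethyl (1S,2R)-2-(dodec-11-en-1-ylamino)cyclopentane-1-carboxylate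
Conditions: 1 (1.3 equiv), K2CO3 (3 equiv), KI (0.1 equiv), MeCN, 60 °C
Reagents that add atoms: none
Why: Finkelstein-assisted SN2 N-alkylation of an α-branched primary amine, which stops at the more hindered secondary amine when the amine is in slight excess; neither stereocentre is touched under carbonate.

Step 2
Reactants: 3 ethyl (1S,2R)-2-(dodec-11-en-1-ylamino)cyclopentane-1-carboxylate
Product: 4 ethyl (1S,2R)-2-[(benzoyloxy)(dodec-11-en-1-yl)amino]cyclopentane-1-carboxylate
Conditions: (PhCO2)2 (1.2 equiv), K2HPO4 (1.5 equiv), DMF, 0 °C to rt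
Reagents that add atoms: dibenzoyl peroxide, O=C(OOC(=O)c1ccccc1)c1ccccc1
Why: Electrophilic N-oxygenation (SN2 attack of the amine on the peroxide O–O bond) installs the future ring N–O bond as a stable O-benzoyl hydroxylamine that cannot over-oxidise; the terminal alkene and both stereocentres are inert.

Step 3
Reactants: 4 ethyl (1S,2R)-2-[(benzoyloxy)(dodec-11-en-1-yl)amino]cyclopentane-1-carboxylate
Product: 6 (3aS,6aR)-1-(dodec-11-en-1-yl)hexahydro-3H-cyclopenta[c]isoxazol-3-one, via lithium aminoxide 5 (not isolated)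
Conditions: LiOEt (0.2 equiv), THF, −20 °C to rt; AcOH quench
Reagents that add atoms: none
Why: Alkoxide-catalysed transesterification cascade: ethoxide cleaves the activated benzoate, the freed N–O⁻ closes 5-exo-trig onto the cis ester and releases ethoxide again, so the net change is 4 → 6 + ethyl benzoate; only the cis isomer can lactonise, which locks C3a and C6a.

Step 4
Reactants: 6 (3aS,6aR)-1-(dodec-11-en-1-yl)hexahydro-3H-cyclopenta[c]isoxazol-3-one; 7 8-bromooct-1-ene
Product: 9 (3aS,6aR)-1-(dodec-11-en-1-yl)-3-(oct-7-en-1-yl)hexahydro-1H-cyclopenta[c]isoxazol-3-ol (C3 epimer mixture), via oct-7-en-1-ylmagnesium bromide 8 (not isolated)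
Conditions: 7, Mg, THF, 40 °C; then 6 (8 at 1.15 equiv), THF, −78 °C; aq NH4Cl at −78 °C
Reagents that add atoms: none
Why: Grignard addition to a lactone arrested at the tetrahedral stage (the magnesium hemiketalate of an α-branched lactone survives at −78 °C until quench) gives the cyclic N,O-hemiketal; C3 forms as an inconsequential epimer mixture and C3a/C6a are untouched.

Step 5
Reactants: 9 (3aS,6aR)-1-(dodec-11-en-1-yl)-3-(oct-7-en-1-yl)hexahydro-1H-cyclopenta[c]isoxazol-3-ol
Product: 10 (3S,3aS,6aR)-1-(dodec-11-en-1-yl)-3-(oct-7-en-1-yl)hexahydro-1H-cyclopenta[c]isoxazole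
Conditions: Et3SiH (4 equiv), BF3·OEt2 (2.5 equiv), CH2Cl2, −78 to −20 °C
Reagents that add atoms: none
Why: Ionic hydrogenation of a lactol: BF3 ionises the hemiketal to a bicyclic N,O-oxocarbenium ion (the ion type behind Lewis-acid substitution of 5-acyloxyisoxazolidines) and Et3SiH delivers hydride to its convex face, anti to the C3a–C4 bond, so H-3 ends up cis to H-3a and the octenyl chain sits on the concave face, which is (3S).

Step 6
Reactants: 10 (3S,3aS,6aR)-1-(dodec-11-en-1-yl)-3-(oct-7-en-1-yl)hexahydro-1H-cyclopenta[c]isoxazole; 11 3-bromopyridine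
Product: 13 (3S,3aS,6aR)-1-[12-(pyridin-3-yl)dodecyl]-3-[8-(pyridin-3-yl)octyl]hexahydro-1H-cyclopenta[c]isoxazole (CNP0267546.1), via bis(9-BBN) dialkylborane 12 (not isolated)
Conditions: 9-BBN (2.5 equiv), THF, 0 °C to rt; then 11 (2.6 equiv), Pd(dppf)Cl2 (5 mol %), 3 M aq NaOH, THF/DMF, 65 °C
Reagents that add atoms: 3-bromopyridine (second molar equivalent of 11, one pyridyl ring for each chain end), Brc1cccnc1
Why: Hydroboration then twofold B-alkyl Suzuki–Miyaura coupling: 9-BBN adds anti-Markovnikov to both terminal alkenes and each of the two primary B-alkyl groups transfers to one molecule of 3-bromopyridine after its oxidative addition to zerovalent palladium, so one molecule of 10 consumes two molecules of 11; the N,N,O-trialkylhydroxylamine and all three stereocentres are not affected.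

**Compound list**

1 | ethyl (1S,2R)-2-aminocyclopentane-1-carboxylate hydrochloride | Cl.CCOC(=O)[C@H]1CCC[C@H]1N | starting material
2 | 12-bromododec-1-ene | C=CCCCCCCCCCCBr | starting material
3 | ethyl (1S,2R)-2-(dodec-11-en-1-ylamino)cyclopentane-1-carboxylate | CCOC(=O)[C@H]1CCC[C@H]1NCCCCCCCCCCC=C | intermediate
4 | ethyl (1S,2R)-2-[(benzoyloxy)(dodec-11-en-1-yl)amino]cyclopentane-1-carboxylate | CCOC(=O)[C@H]1CCC[C@H]1N(OC(=O)c2ccccc2)CCCCCCCCCCC=C | intermediate
5 | O-lithium salt of ethyl (1S,2R)-2-[dodec-11-en-1-yl(hydroxy)amino]cyclopentane-1-carboxylate (lithium aminoxide) | CCOC(=O)[C@H]1CCC[C@H]1N([O-])CCCCCCCCCCC=C.[Li+] | intermediate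
6 | (3aS,6aR)-1-(dodec-11-en-1-yl)hexahydro-3H-cyclopenta[c]isoxazol-3-one (cis-fused isoxazolidin-5-one; N1, O2, C3=O) | C=CCCCCCCCCCCN1OC(=O)[C@H]2CCC[C@H]21 | intermediate
7 | 8-bromooct-1-ene | C=CCCCCCCBr | starting material
8 | oct-7-en-1-ylmagnesium bromide | C=CCCCCCC[Mg]Br | intermediate
9 | (3aS,6aR)-1-(dodec-11-en-1-yl)-3-(oct-7-en-1-yl)hexahydro-1H-cyclopenta[c]isoxazol-3-ol (C3 epimer mixture, C3 left undefined) | C=CCCCCCCCCCCN1OC(O)(CCCCCCC=C)[C@H]2CCC[C@H]21 | intermediate
10 | (3S,3aS,6aR)-1-(dodec-11-en-1-yl)-3-(oct-7-en-1-yl)hexahydro-1H-cyclopenta[c]isoxazole | C=CCCCCCCCCCCN1O[C@@H](CCCCCCC=C)[C@H]2CCC[C@H]21 | intermediate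
11 | 3-bromopyridine | Brc1cccnc1 | starting material
12 | (3S,3aS,6aR)-1-[12-(9-borabicyclo[3.3.1]nonan-9-yl)dodecyl]-3-[8-(9-borabicyclo[3.3.1]nonan-9-yl)octyl]hexahydro-1H-cyclopenta[c]isoxazole | C1CCC2CCCC1B2CCCCCCCCCCCCN1O[C@@H](CCCCCCCCB2C3CCCC2CCC3)[C@H]2CCC[C@H]21 | intermediate
13 | (3S,3aS,6aR)-1-[12-(pyridin-3-yl)dodecyl]-3-[8-(pyridin-3-yl)octyl]hexahydro-1H-cyclopenta[c]isoxazole | c1cncc(CCCCCCCCCCCCN2O[C@@H](CCCCCCCCc3cccnc3)[C@H]3CCC[C@H]32)c1 | target

**Totals**

Total step count: 6. Longest linear sequence: 6 steps (1 → 3 → 4 → 6 → 9 → 10 → 13).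

**Three steps most likely to fail**

Step 3 (acyl-transfer lactonisation). The cascade may stall at the open N-hydroxy ester, or ethoxide may epimerise C1 to the trans ester, which cannot close. The fallback sets out from 4: LiOH·H2O in THF/H2O at 0 °C cleaves both the benzoate and the ethyl ester to give (1S,2R)-2-[dodec-11-en-1-yl(hydroxy)amino]cyclopentane-1-carboxylic acid F1. This is closed by dehydrative O-acylation with EDC·HCl in CH2Cl2 at 0 °C, and the route is rejoined at 6.

Step 4 (Grignard mono-addition). The N–O⁻ leaving group may let the tetrahedral intermediate collapse, leading to double addition, or the Grignard reagent may attack nitrogen of the O-acyl hydroxylamine. The fallback sets out from 6: MeNH(OMe)·HCl and i-PrMgCl in THF at −20 °C open the lactone to the Weinreb amide (1S,2R)-2-[dodec-11-en-1-yl(hydroxy)amino]-N-methoxy-N-methylcyclopentane-1-carboxamide F2. Treatment with 8 (2.5 equiv; the first equivalent deprotonates N–OH) in THF at 0 °C gives a chelated adduct that cannot over-add. On work-up the β-(hydroxyamino) ketone closes by itself to the hemiketal, and the route is rejoined at 9.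

Step 5 (ionic hydrogenation). Facial selectivity at the N,O-oxocarbenium ion may be lower than expected, or the hemiketal may ring-open and lose the hydroxylamine under BF3. The fallback sets out from 9 and replaces the cation logic by an SN2 closure. NaBH4 in EtOH at 0 °C reduces the open keto tautomer; Felkin–Anh attack anti to the bulkier nitrogen-bearing ring carbon and past the α-hydrogen is expected to favour (1R)-1-{(1S,2R)-2-[dodec-11-en-1-yl(hydroxy)amino]cyclopentyl}non-8-en-1-ol F3, which is separated from its epimer. Mitsunobu cyclodehydration (Bu3P, 1,1'-(azodicarbonyl)dipiperidine, toluene, rt) then has the N–OH group displace the activated carbinol with inversion to give the (3S) ring, and the route is rejoined at 10.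

**Further compounds**

F1 | step 3 | (1S,2R)-2-[dodec-11-en-1-yl(hydroxy)amino]cyclopentane-1-carboxylic acid | OC(=O)[C@H]1CCC[C@H]1N(O)CCCCCCCCCCC=C
F2 | step 4 | (1S,2R)-2-[dodec-11-en-1-yl(hydroxy)amino]-N-methoxy-N-methylcyclopentane-1-carboxamide | CON(C)C(=O)[C@H]1CCC[C@H]1N(O)CCCCCCCCCCC=C
F3 | step 5 | (1R)-1-{(1S,2R)-2-[dodec-11-en-1-yl(hydroxy)amino]cyclopentyl}non-8-en-1-ol | O[C@H](CCCCCCC=C)[C@H]1CCC[C@H]1N(O)CCCCCCCCCCC=C
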